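**Retrosynthetic overview**
1. Target 14 ⇐ hydroxy aldehyde 13 by one oxidation (secondary alcohol → ketone, CHO → CO2H).
2. 13 ⇐ linear tetraenal 12 by an intramolecular Diels–Alder reaction. The cyclohexene (bonds C3a–C7a and C4–C5) and the cyclopentane close in the same step, steered by the three tether stereocentres.
3. 12 ⇐ β-hydroxy aldehyde 11 by Wittig olefination (dienophile C=C).
4. 11 ⇐ racemic trienal 9 + propanal by an L-proline cross-aldol run as a dynamic kinetic resolution. All absolute stereochemistry originates here.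
5. 9 ⇐ (E)-2-ethylhex-2-enal 1 by γ-dimethoxymethylation, Wittig and Horner–Wadsworth–Emmons chain extension, then acetal hydrolysis.

Assumption: ylide 5 is taken as a purchasable reagent (otherwise one operation from propyltriphenylphosphonium bromide, n-BuLi and ethyl formate), and commercial 1 is the E isomer.

**Step 1**
Reactants: 1 (E)-2-ethylhex-2-enal; 2 trimethyl orthoformate
Product: 4 rac-(E)-2,4-diethyl-5,5-dimethoxypent-2-enal, via silyl dienol ether 3 (not isolated)
Conditions: TMSOTf (1.3 equiv), i-Pr2NEt (1.2 equiv), CH2Cl2, 0 °C, 1 h; then HC(OMe)3 (1.1 equiv), −78 → −20 °C; aq. NaHCO3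
Reagents that add atoms: trimethylsilyl triflate, C[Si](C)(C)OS(=O)(=O)C(F)(F)F (its silyl group sits in 3 only)
Why: One-pot silyl dienol ether formation and vinylogous Mukaiyama reaction with the dimethoxycarbenium ion is γ-selective (α-attack would build a quaternary centre and lose conjugation), so the later ketone carbon is attached as a masked aldehyde; the new C4 centre is left racemic because it becomes the enolisable α-carbon of 9 and is fixed only in step 5.

**Step 2**
Reactants: 4 rac-(E)-2,4-diethyl-5,5-dimethoxypent-2-enal; 5 2-(triphenylphosphoranylidene)butanal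
Product: 6 rac-(2E,4E)-2,4,6-triethyl-7,7-dimethoxyhepta-2,4-dienal
Conditions: toluene, 90 °C, 16 h
Reagents that add atoms: none
Why: Wittig olefination with a formyl-stabilised ylide adds one (E)-CH=C(Et) unit with high E selectivity and leaves the acetal untouched.

**Step 3**
Reactants: 6 rac-(2E,4E)-2,4,6-triethyl-7,7-dimethoxyhepta-2,4-dienal; 7 diethyl benzylphosphonate
Product: 8 rac-[(1E,3E,5E)-3,5,7-triethyl-8,8-dimethoxyocta-1,3,5-trien-1-yl]benzene
Conditions: 7, NaH, THF, 0 °C, 30 min; then 6, 0 °C → rt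
Reagents that add atoms: none
Why: Horner–Wadsworth–Emmons olefination with the benzylphosphonate anion installs the (E)-styryl terminus, addition to the aldehyde being much faster than deprotonation of the remote allylic C–H.

**Step 4**
Reactants: 8 rac-[(1E,3E,5E)-3,5,7-triethyl-8,8-dimethoxyocta-1,3,5-trien-1-yl]benzene
Product: 9 rac-(3E,5E,7E)-2,4,6-triethyl-8-phenylocta-3,5,7-trienal
Conditions: PPTS (0.2 equiv), acetone/H2O (9:1), 40 °C, 2 h; used at once
Reagents that add atoms: water, O
Why: Mild acid hydrolysis of the dimethyl acetal frees the α-branched aldehyde without moving the triene into conjugation with the carbonyl; the aldehyde is racemic and is carried on immediately.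

**Step 5**
Reactants: 9 rac-(3E,5E,7E)-2,4,6-triethyl-8-phenylocta-3,5,7-trienal; 10 propanal
Product: 11 (2S,3S,4R,5E,7E,9E)-4,6,8-triethyl-3-hydroxy-2-methyl-10-phenyldeca-5,7,9-trienal
Conditions: L-proline (20 mol %), DMF, 4 °C; propanal (3 equiv) added over 24 h by syringe pump, then 24 h more
Reagents that add atoms: none
Why: Proposed new method: an L-proline aldehyde–aldehyde cross-aldol run as a dynamic kinetic resolution of a skipped-polyenyl aldehyde — the C2–H of 9 is both α-formyl and allylic to the styryl diene, so proline should racemise it through its conjugated enamine/enol faster than C–C bond formation, while the anti-enamine of propanal adds through the carboxylic-acid-directed Houk–List chair to the Re face of only that enantiomer, (R)-9, whose Felkin–Anh face (alkenyl as the large group) is the same face, which fixes C2 (S), C3 (S) and C4 (R) of 11 in one event (2,3-anti, 3,4-syn); the closest known reaction types are the proline-catalysed cross-aldol of two aldehydes and amine-mediated dynamic kinetic resolutions of enolisable α-branched aldehydes.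

**Step 6**
Reactants: 11 (2S,3S,4R,5E,7E,9E)-4,6,8-triethyl-3-hydroxy-2-methyl-10-phenyldeca-5,7,9-trienal; 5 2-(triphenylphosphoranylidene)butanal
Product: 13 (1R,2R,3R,3aS,4S,5R,7aS)-1,4,5,7-tetraethyl-2-hydroxy-3-methyl-5-[(E)-2-phenylethenyl]-2,3,3a,4,5,7a-hexahydro-1H-indene-4-carbaldehyde, via hydroxy tetraenal 12 (not isolated)
Conditions: 5 (1.15 equiv), BHT (cat.), toluene, 60 °C, 12 h; then 90 °C, 12 h
Reagents that add atoms: none
Why: Wittig olefination gives the (E)-2-ethyl enal 12, which on warming undergoes an intramolecular Diels–Alder reaction through the formyl-endo, trans-fused transition state in which the C4–H and C6–H of the tether lie in the planes of dienophile and diene (minimal 1,3-allylic strain against the two vinylic ethyl groups), so the tether centres set C3a, C4, C5 and C7a while both rings close.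

**Step 7**
Reactants: 13 (1R,2R,3R,3aS,4S,5R,7aS)-1,4,5,7-tetraethyl-2-hydroxy-3-methyl-5-[(E)-2-phenylethenyl]-2,3,3a,4,5,7a-hexahydro-1H-indene-4-carbaldehyde
Product: 14 isospiculoic acid A, (1R,3R,3aS,4S,5R,7aS)-1,4,5,7-tetraethyl-3-methyl-2-oxo-5-[(E)-2-phenylethenyl]-2,3,3a,4,5,7a-hexahydro-1H-indene-4-carboxylic acid
Conditions: CrO3, H2SO4, acetone/H2O, 0 °C, 1 h; i-PrOH quench
Reagents that add atoms: water, O
Why: Jones oxidation takes the secondary alcohol to the ketone and the aldehyde (through its hydrate) to the carboxylic acid in one operation; C1 and C3 already sit in the all-trans arrangement, which should be the thermodynamically preferred one on the trans-fused hydrindanone, so acid-mediated enolisation is not expected to erode them.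

**Compound list**
1 | (E)-2-ethylhex-2-enal | CCC/C=C(CC)/C=O | starting material
2 | trimethyl orthoformate | COC(OC)OC | starting material
3 | (3E)-2-ethyl-1-(trimethylsilyloxy)hexa-1,3-diene (mixture at the enol ether bond) | CC/C=C/C(CC)=CO[Si](C)(C)C | intermediate
4 | rac-(E)-2,4-diethyl-5,5-dimethoxypent-2-enal | O=C/C(CC)=C/C(CC)C(OC)OC | intermediate
5 | 2-(triphenylphosphoranylidene)butanal | CCC(C=O)=P(c1ccccc1)(c1ccccc1)c1ccccc1 | starting material
6 | rac-(2E,4E)-2,4,6-triethyl-7,7-dimethoxyhepta-2,4-dienal | O=C/C(CC)=C/C(CC)=C/C(CC)C(OC)OC | intermediate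
7 | diethyl benzylphosphonate | CCOP(=O)(Cc1ccccc1)OCC | starting material
8 | rac-[(1E,3E,5E)-3,5,7-triethyl-8,8-dimethoxyocta-1,3,5-trien-1-yl]benzene | COC(OC)C(CC)/C=C(CC)/C=C(CC)/C=C/c1ccccc1 | intermediate
9 | rac-(3E,5E,7E)-2,4,6-triethyl-8-phenylocta-3,5,7-trienal | O=CC(CC)/C=C(CC)/C=C(CC)/C=C/c1ccccc1 | intermediate
10 | propanal | CCC=O | starting material
11 | (2S,3S,4R,5E,7E,9E)-4,6,8-triethyl-3-hydroxy-2-methyl-10-phenyldeca-5,7,9-trienal | O=C[C@@H](C)[C@@H](O)[C@H](CC)/C=C(CC)/C=C(CC)/C=C/c1ccccc1 | intermediate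
12 | (2E,4R,5R,6R,7E,9E,11E)-2,6,8,10-tetraethyl-5-hydroxy-4-methyl-12-phenyldodeca-2,7,9,11-tetraenal | O=C/C(CC)=C/[C@@H](C)[C@@H](O)[C@H](CC)/C=C(CC)/C=C(CC)/C=C/c1ccccc1 | intermediate
13 | (1R,2R,3R,3aS,4S,5R,7aS)-1,4,5,7-tetraethyl-2-hydroxy-3-methyl-5-[(E)-2-phenylethenyl]-2,3,3a,4,5,7a-hexahydro-1H-indene-4-carbaldehyde | CCC1=C[C@](/C=C/c2ccccc2)(CC)[C@@](CC)(C=O)[C@H]2[C@H]1[C@@H](CC)[C@H](O)[C@@H]2C | intermediate
14 | isospiculoic acid A, (1R,3R,3aS,4S,5R,7aS)-1,4,5,7-tetraethyl-3-methyl-2-oxo-5-[(E)-2-phenylethenyl]-2,3,3a,4,5,7a-hexahydro-1H-indene-4-carboxylic acid | CCC1=C[C@](/C=C/c2ccccc2)(CC)[C@@](CC)(C(=O)O)[C@H]2[C@H]1[C@@H](CC)C(=O)[C@@H]2C | target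

**Step count**
Total steps: 7. Longest linear sequence: 7 (1 → 14).

**Steps most likely to fail**

Step 5 (the proposed new step). The risk is that racemisation of 9 is slower than the aldol, or that 9 drifts into conjugation. The fallback uses only known chemistry, sets out from racemic 9 and comes back at 11. The same proline cross-aldol is run as an ordinary catalyst-controlled reaction (−10 °C, short contact time, no reliance on in-flask racemisation). (R)-9 then gives 11 and (S)-9 gives its C4 epimer, (2S,3S,4S,5E,7E,9E)-4,6,8-triethyl-3-hydroxy-2-methyl-10-phenyldeca-5,7,9-trienal F1. The two diastereomers are separated on silica (50 % ceiling on 11) and pure 11 goes on.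

Step 6. The risk is that the free β-hydroxy aldehyde dehydrates or undergoes retro-aldol at the temperature the formyl ylide needs. The fallback sets out from 11 and comes back at 12. Olefination at room temperature with the more reactive ester ylide ethyl 2-(triphenylphosphoranylidene)butanoate (CH2Cl2, 23 °C) gives ethyl (2E,4R,5R,6R,7E,9E,11E)-2,6,8,10-tetraethyl-5-hydroxy-4-methyl-12-phenyldodeca-2,7,9,11-tetraenoate F2. Reduction with i-Bu2AlH (CH2Cl2, −78 °C) gives (2E,4R,5R,6R,7E,9E,11E)-2,6,8,10-tetraethyl-4-methyl-12-phenyldodeca-2,7,9,11-tetraene-1,5-diol F3. Chemoselective oxidation of the allylic alcohol with MnO2 (CH2Cl2, 0 °C) gives 12, which is then warmed in toluene (80–90 °C) to 13.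

Step 7. The risk is that the aldehyde, which is neopentyl between two quaternary carbons, oxidises slowly while prolonged acid contact damages the styryl and cyclohexene double bonds. The fallback sets out from 13 and comes back at 14 by two chemoselective oxidations. NaClO2/NaH2PO4/2-methyl-2-butene (t-BuOH/H2O) gives (1R,2R,3R,3aS,4S,5R,7aS)-1,4,5,7-tetraethyl-2-hydroxy-3-methyl-5-[(E)-2-phenylethenyl]-2,3,3a,4,5,7a-hexahydro-1H-indene-4-carboxylic acid F4. Dess–Martin periodinane (NaHCO3, CH2Cl2) then gives 14.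

**Further compounds**
F1 | step 5 | (2S,3S,4S,5E,7E,9E)-4,6,8-triethyl-3-hydroxy-2-methyl-10-phenyldeca-5,7,9-trienal | O=C[C@@H](C)[C@@H](O)[C@@H](CC)/C=C(CC)/C=C(CC)/C=C/c1ccccc1
F2 | step 6 | ethyl (2E,4R,5R,6R,7E,9E,11E)-2,6,8,10-tetraethyl-5-hydroxy-4-methyl-12-phenyldodeca-2,7,9,11-tetraenoate | CCOC(=O)/C(CC)=C/[C@@H](C)[C@@H](O)[C@H](CC)/C=C(CC)/C=C(CC)/C=C/c1ccccc1
F3 | step 6 | (2E,4R,5R,6R,7E,9E,11E)-2,6,8,10-tetraethyl-4-methyl-12-phenyldodeca-2,7,9,11-tetraene-1,5-diol | OC/C(CC)=C/[C@@H](C)[C@@H](O)[C@H](CC)/C=C(CC)/C=C(CC)/C=C/c1ccccc1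
F4 | step 7 | (1R,2R,3R,3aS,4S,5R,7aS)-1,4,5,7-tetraethyl-2-hydroxy-3-methyl-5-[(E)-2-phenylethenyl]-2,3,3a,4,5,7a-hexahydro-1H-indene-4-carboxylic acid | CCC1=C[C@](/C=C/c2ccccc2)(CC)[C@@](CC)(C(=O)O)[C@H]2[C@H]1[C@@H](CC)[C@H](O)[C@@H]2C
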